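**Strategy.** Everything rests on disconnecting the C1–C10 bond of ring A (labdane numbering): C10 is the quaternary ring-fusion carbon that carries the angular methyl C20, and C1 is its methylene neighbour. Ring B is built first as an enantioenriched methylidenecyclohexane whose exocyclic C10=C20 alkene sits next to C5, and C5 carries a β-keto ester/vinyl ketone chain (C4, C3, C2=C1). Hydrogen-atom transfer from an iron hydride to C20 unmasks the tertiary C10 radical with its methyl already in place. Its 6-endo Giese addition to C1 closes ring A and sets the C10 quaternary centre and the trans ring fusion in one operation. The C3 ketone then directs the C4 methylation.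

Key step: step 9

Remark: atoms are numbered as in labdanes (C1–C10 decalin, C11–C16 side chain, C17 on C8, C18 and C19 on C4, C20 on C10); α is the face opposite to C20.
Assumption: where a chiral ligand is named, the enantiomer is meant that delivers the configuration drawn for 5.

**Step 1**
Reactants: 1 1,4-dioxaspiro[4.5]dec-6-en-8-one; 2 (4-bromobut-1-yn-1-yl)trimethylsilane
Product: 5 (6S,7S)-7-methyl-6-[4-(trimethylsilyl)but-3-yn-1-yl]-1,4-dioxaspiro[4.5]decan-8-one, via Grignard reagent 3 (not isolated), via magnesium enolate 4 (not isolated)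
Conditions: 2, Mg, Et2O; then 1, CuBr·SMe2 (5 mol %), chiral 1-[2-(diphenylphosphino)ferrocenyl]ethyldicyclohexylphosphine (Josiphos, 6 mol %), tBuOMe, −78 °C; then MeI, DMPU, −78 → 0 °C
Reagents that add atoms: iodomethane, CI
Why: Copper-catalysed asymmetric conjugate addition of a Grignard reagent with enolate trapping (three-component coupling), in which the chiral diphosphine–copper complex selects the enone face and sets C6 (C9 of the target), and iodomethane alkylates the magnesium enolate anti to the new chain to give the trans-6,7 product.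

**Step 2**
Reactants: 5
Product: 6 (6S,7S,8R)-7-methyl-6-[4-(trimethylsilyl)but-3-yn-1-yl]-1,4-dioxaspiro[4.5]decan-8-ol
Conditions: LiBH(sBu)3, THF, −78 °C
Reagents that add atoms: none
Why: Diastereoselective ketone reduction in which the bulky hydride attacks equatorially and should give the axial alcohol cis to the equatorial 7-methyl group, a permanent sp3 anchor that also places the later leaving group trans-diaxial to H8.

**Step 3**
Reactants: 6
Product: 7 tert-butyl(dimethyl){[(6S,7S,8R)-7-methyl-6-[4-(trimethylsilyl)but-3-yn-1-yl]-1,4-dioxaspiro[4.5]decan-8-yl]oxy}silane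
Conditions: TBSOTf, 2,6-lutidine, CH2Cl2, 0 °C
Reagents that add atoms: tert-butyldimethylsilyl triflate, CC(C)(C)[Si](C)(C)OS(=O)(=O)C(F)(F)F
Why: Silylation with the reactive silyl triflate protects the hindered axial secondary alcohol without touching the ketal or the silyl alkyne.

**Step 4**
Reactants: 7
Product: 8 (2S,3S,4R)-4-[(tert-butyldimethylsilyl)oxy]-3-methyl-2-[4-(trimethylsilyl)but-3-yn-1-yl]cyclohexan-1-one
Conditions: PPTS, acetone/H2O, 60 °C
Reagents that add atoms: water, O
Why: Mild acid-catalysed ketal hydrolysis (transketalisation to acetone) frees the C10 ketone while the secondary silyl ether survives, and the chain at C2 stays in its thermodynamically preferred equatorial position.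

**Step 5**
Reactants: 8
Product: 11 methyl 2-[(1S,3S,4S,5R)-5-[(tert-butyldimethylsilyl)oxy]-4-methyl-2-oxo-3-[4-(trimethylsilyl)but-3-yn-1-yl]cyclohexyl]acetate, via kinetic lithium enolate 9 (not isolated), via C1 epimer 10 (not isolated)
Conditions: LiN(iPr)2 (LDA), THF, −78 °C; BrCH2CO2Me, −78 → −20 °C; then DBU, CH2Cl2, rt
Reagents that add atoms: methyl bromoacetate, COC(=O)CBr
Why: Kinetic enolate alkylation on the CH2 side of the ketone followed by base-mediated epimerisation, in which the new centre (C5 of the target) settles cis to the C3 chain because only the all-equatorial 2,6-cis ketone avoids a 1,3-diaxial clash with the axial silyloxy group, while the non-epimerisable C4 and C5 centres keep the absolute configuration.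

**Step 6**
Reactants: 11
Product: 12 methyl 2-[(1S,3S,4S,5R)-5-[(tert-butyldimethylsilyl)oxy]-4-methyl-2-methylidene-3-[4-(trimethylsilyl)but-3-yn-1-yl]cyclohexyl]acetate
Conditions: Zn, CH2Br2, TiCl4, THF/CH2Cl2, 0 °C → rt
Reagents that add atoms: dibromomethane, BrCBr
Why: Takai–Lombardo methylenation, whose non-basic titanium–zinc methylene reagent should convert the hindered, enolisable ketone into the exocyclic alkene without epimerisation or attack on the ester.

**Step 7**
Reactants: 12
Product: 14 methyl 2-[(1S,3S,4S,5R)-5-[(tert-butyldimethylsilyl)oxy]-4-methyl-2-methylidene-3-[4-(trimethylsilyl)but-3-yn-1-yl]cyclohexyl]-3-hydroxypent-4-enoate (mixture of diastereomers at C2 and C3 of the pentenoate), via lithium ester enolate 13 (not isolated)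
Conditions: LiN(iPr)2 (LDA), THF, −78 °C; acrolein; then AcOH
Reagents that add atoms: acrolein, C=CC=O
Why: Aldol addition of the lithium ester enolate to acrolein in the 1,2 sense installs C3, C2 and C1; the two new stereocentres are of no consequence because both are removed or become epimerisable in step 8.

**Step 8**
Reactants: 14
Product: 15 methyl 2-[(1S,3S,4S,5R)-5-[(tert-butyldimethylsilyl)oxy]-4-methyl-2-methylidene-3-[4-(trimethylsilyl)but-3-yn-1-yl]cyclohexyl]-3-oxopent-4-enoate (C2 epimers, partly enolised)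
Conditions: Dess–Martin periodinane, NaHCO3, CH2Cl2, 0 °C
Reagents that add atoms: none
Why: Mild oxidation of the allylic alcohol gives the vinyl ketone β-keto ester (a substituted Nazarov-type reagent), which is used at once to avoid polymerisation.

**Step 9**
Reactants: 15
Product: 16 methyl 7α-[(tert-butyldimethylsilyl)oxy]-3-oxo-16-(trimethylsilyl)-14,15,18-trinor-8βH-labd-13(16)-yn-19-oate (trans-decalin with 5α-H, 10β-CH3, 9β side chain, 17-CH3 α; C4 epimers)
Conditions: Fe(acac)3 (30 mol %), PhSiH3, EtOH/(CH2OH)2 (5:1), 0.01 M, 60 °C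
Reagents that add atoms: none
Why: Hydrogen-atom transfer from an iron hydride (formed from Fe(acac)3 and PhSiH3) to the terminal carbon C20 of the C10=C20 methylidene gives the tertiary C10 radical, which adds to C1, the β-carbon of the vinyl ketone, and the resulting α-keto radical at C2 is reduced and protonated. The closest known reaction type is the iron-mediated reductive olefin coupling (hydrogen-atom-transfer-initiated Giese reaction) in its intramolecular form, and the closure mirrors the second ring closure of radical polyene cyclisations. Ring A closes in the 6-endo-trig mode, because attack at C1 is polarity-matched and gives a stabilised radical, whereas 5-exo attack at C2 would give a primary radical on a strained cyclopentanone. The new quaternary centre C10 is controlled by the C5 stereocentre: in the chair–chair transition state the C5 tether stays equatorial on ring B and C1 bonds to the α-face of C10, so the methyl becomes axial (β) and the decalin trans-fused, and the equatorial C9 chain disfavours the alternative that keeps the methyl equatorial. The step needs chemoselective hydrogen-atom transfer to the electron-rich 1,1-disubstituted alkene in the presence of the enone and the silyl alkyne, which the far higher reactivity of such alkenes towards metal hydrides should secure, and high dilution lets ring closure outrun reduction of the radical. C4 stays epimerisable as a β-keto ester and is fixed in step 10.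

**Step 10**
Reactants: 16
Product: 17 methyl 7α-[(tert-butyldimethylsilyl)oxy]-3-oxo-16-(trimethylsilyl)-14,15-dinor-8βH-labd-13(16)-yn-19-oate (4α-CH3, 4β-CO2CH3)
Conditions: MeI, K2CO3, acetone, 50 °C
Reagents that add atoms: iodomethane, CI
Why: C-alkylation of the β-keto ester enolate, in which iodomethane approaches the α-face because the β-face of C4 is blocked by the 1,3-diaxial C20 methyl, so the new methyl becomes C18 (α, equatorial) and the ester C19 (β, axial).

**Step 11**
Reactants: 17
Product: 19 methyl 7α-[(tert-butyldimethylsilyl)oxy]-16-(trimethylsilyl)-14,15-dinor-8βH-labd-13(16)-yn-19-oate, via tosylhydrazone 18 (not isolated)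
Conditions: TsNHNH2, MeOH, 65 °C; then catecholborane, CHCl3, 0 °C; NaOAc·3H2O, 60 °C
Reagents that add atoms: none
Why: Reductive deoxygenation of the ketone through its tosylhydrazone (Caglioti-type reduction), in which hydride addition, loss of sulfinate and extrusion of nitrogen leave the C3 methylene without affecting ester, silyl ether or silyl alkyne.

**Step 12**
Reactants: 19
Product: 20 methyl 7α-hydroxy-14,15-dinor-8βH-labd-13(16)-yn-19-oate
Conditions: Bu4NF, THF, rt
Reagents that add atoms: none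
Why: Fluoride-mediated desilylation removes the silyl ether and the alkynyl silyl group in one operation.

**Step 13**
Reactants: 20
Product: 21 methyl 14,15-dinorlabd-7-en-13(16)-yn-19-oate
Conditions: Martin sulfurane Ph2S[OC(CF3)2Ph]2, CH2Cl2, 0 °C → rt
Reagents that add atoms: none
Why: Dehydration by anti-periplanar E2-type elimination, in which the axial 7α-oxysulfonium group and the axial 8β-hydrogen are trans-diaxial and the trisubstituted Δ7 alkene (Zaitsev product) should dominate over the Δ6 isomer.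

**Step 14**
Reactants: 21
Product: 22 methyl 7α,8α-dihydroxy-14,15-dinorlabd-13(16)-yn-19-oate
Conditions: OsO4 (2 mol %), NMO, acetone/H2O, rt
Reagents that add atoms: N-methylmorpholine N-oxide, C[N+]1([O-])CCOCC1; water, O
Why: Catalytic syn-dihydroxylation (Upjohn conditions) on the α-face of the Δ7 alkene, opposite the axial C20 methyl, sets C7 (α-OH) and C8 (α-OH, β-CH3) as the cis-diol, while the terminal alkyne is inert.

**Step 15**
Reactants: 22
Product: 23 14,15-dinorlabd-13(16)-yne-7α,8α,19-triol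
Conditions: LiAlH4, THF, 0 → 60 °C
Reagents that add atoms: none
Why: Hydride reduction of the hindered axial C19 ester to the primary alcohol, which changes no stereocentre.

**Step 16**
Reactants: 23
Product: 24 labda-13(16),14-diene-7α,8α,19-triol
Conditions: second-generation Grubbs catalyst RuCl2(=CHPh)(PCy3)(H2IMes) (5 mol %), ethylene (1 atm), CH2Cl2, 40 °C
Reagents that add atoms: ethylene, C=C
Why: Cross enyne metathesis of the terminal alkyne with ethylene gives the 2-substituted buta-1,3-diene (C13(=C16)–C14=C15); no other alkene is present and free hydroxyl groups are tolerated.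

**Step 17**
Reactants: 24
Product: 25 3-[(7α,8α-dihydroxylabda-13(16),14-dien-19-yl)oxy]-3-oxopropanoic acid
Conditions: Meldrum's acid, toluene, 90 °C
Reagents that add atoms: Meldrum's acid (2,2-dimethyl-1,3-dioxane-4,6-dione), CC1(C)OC(=O)CC(=O)O1
Why: Ring-opening acylation of Meldrum's acid by the primary C19 hydroxyl gives the malonic half ester, since the tertiary C8 and the hindered axial C7 hydroxyls should react much more slowly.

**Step 18**
Reactants: 25; 26 4-hydroxybenzaldehyde
Product: 27 7α,8α-dihydroxylabda-13(16),14-dien-19-yl (E)-3-(4-hydroxyphenyl)prop-2-enoate (target)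
Conditions: pyridine, piperidine (cat.), 70 °C
Reagents that add atoms: none
Why: Knoevenagel–Doebner condensation of the malonic half ester with the aldehyde, followed by decarboxylation, gives the (E)-cinnamate directly and needs no protection of the phenol.

**Compound list**

1 | 1,4-dioxaspiro[4.5]dec-6-en-8-one | O=C1C=CC2(OCCO2)CC1 | starting material
2 | (4-bromobut-1-yn-1-yl)trimethylsilane | C[Si](C)(C)C#CCCBr | starting material
3 | [4-(trimethylsilyl)but-3-yn-1-yl]magnesium bromide | C[Si](C)(C)C#CCC[Mg]Br | intermediate (not isolated)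
4 | bromomagnesium enolate, (6S)-6-[4-(trimethylsilyl)but-3-yn-1-yl]-1,4-dioxaspiro[4.5]dec-7-en-8-olate | C[Si](C)(C)C#CCC[C@H]1C=C(O[Mg]Br)CCC12OCCO2 | intermediate (not isolated)
5 | (6S,7S)-7-methyl-6-[4-(trimethylsilyl)but-3-yn-1-yl]-1,4-dioxaspiro[4.5]decan-8-one | C[Si](C)(C)C#CCC[C@H]1[C@H](C)C(=O)CCC12OCCO2 | intermediate
6 | (6S,7S,8R)-7-methyl-6-[4-(trimethylsilyl)but-3-yn-1-yl]-1,4-dioxaspiro[4.5]decan-8-ol | C[Si](C)(C)C#CCC[C@H]1[C@H](C)[C@H](O)CCC12OCCO2 | intermediate
7 | tert-butyl(dimethyl){[(6S,7S,8R)-7-methyl-6-[4-(trimethylsilyl)but-3-yn-1-yl]-1,4-dioxaspiro[4.5]decan-8-yl]oxy}silane | C[Si](C)(C)C#CCC[C@H]1[C@H](C)[C@H](O[Si](C)(C)C(C)(C)C)CCC12OCCO2 | intermediate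
8 | (2S,3S,4R)-4-[(tert-butyldimethylsilyl)oxy]-3-methyl-2-[4-(trimethylsilyl)but-3-yn-1-yl]cyclohexan-1-one | C[Si](C)(C)C#CCC[C@H]1[C@H](C)[C@H](O[Si](C)(C)C(C)(C)C)CCC1=O | intermediate
9 | kinetic lithium enolate of 8 (C1=C6 enolate, other centres as in 8) | C[Si](C)(C)C#CCC[C@H]1[C@H](C)[C@H](O[Si](C)(C)C(C)(C)C)CC=C1O[Li] | intermediate (not isolated)
10 | methyl 2-[(1R,3S,4S,5R)-5-[(tert-butyldimethylsilyl)oxy]-4-methyl-2-oxo-3-[4-(trimethylsilyl)but-3-yn-1-yl]cyclohexyl]acetate (C1 epimer of 11) | C[Si](C)(C)C#CCC[C@H]1[C@H](C)[C@H](O[Si](C)(C)C(C)(C)C)C[C@H](CC(=O)OC)C1=O | intermediate (not isolated)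
11 | methyl 2-[(1S,3S,4S,5R)-5-[(tert-butyldimethylsilyl)oxy]-4-methyl-2-oxo-3-[4-(trimethylsilyl)but-3-yn-1-yl]cyclohexyl]acetate | C[Si](C)(C)C#CCC[C@H]1[C@H](C)[C@H](O[Si](C)(C)C(C)(C)C)C[C@@H](CC(=O)OC)C1=O | intermediate
12 | methyl 2-[(1S,3S,4S,5R)-5-[(tert-butyldimethylsilyl)oxy]-4-methyl-2-methylidene-3-[4-(trimethylsilyl)but-3-yn-1-yl]cyclohexyl]acetate | C[Si](C)(C)C#CCC[C@H]1[C@H](C)[C@H](O[Si](C)(C)C(C)(C)C)C[C@@H](CC(=O)OC)C1=C | intermediate
13 | lithium ester enolate of 12 | C[Si](C)(C)C#CCC[C@H]1[C@H](C)[C@H](O[Si](C)(C)C(C)(C)C)C[C@@H](C=C(OC)O[Li])C1=C | intermediate (not isolated)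
14 | methyl 2-[(1S,3S,4S,5R)-5-[(tert-butyldimethylsilyl)oxy]-4-methyl-2-methylidene-3-[4-(trimethylsilyl)but-3-yn-1-yl]cyclohexyl]-3-hydroxypent-4-enoate (diastereomer mixture at C2 and C3 of the pentenoate) | C[Si](C)(C)C#CCC[C@H]1[C@H](C)[C@H](O[Si](C)(C)C(C)(C)C)C[C@@H](C(C(=O)OC)C(O)C=C)C1=C | intermediate
15 | methyl 2-[(1S,3S,4S,5R)-5-[(tert-butyldimethylsilyl)oxy]-4-methyl-2-methylidene-3-[4-(trimethylsilyl)but-3-yn-1-yl]cyclohexyl]-3-oxopent-4-enoate (C2 epimers) | C[Si](C)(C)C#CCC[C@H]1[C@H](C)[C@H](O[Si](C)(C)C(C)(C)C)C[C@@H](C(C(=O)OC)C(=O)C=C)C1=C | intermediate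
16 | methyl 7α-[(tert-butyldimethylsilyl)oxy]-3-oxo-16-(trimethylsilyl)-14,15,18-trinor-8βH-labd-13(16)-yn-19-oate (C4 epimers) | C[Si](C)(C)C#CCC[C@H]1[C@H](C)[C@H](O[Si](C)(C)C(C)(C)C)C[C@H]2C(C(=O)OC)C(=O)CC[C@@]21C | intermediate
17 | methyl 7α-[(tert-butyldimethylsilyl)oxy]-3-oxo-16-(trimethylsilyl)-14,15-dinor-8βH-labd-13(16)-yn-19-oate | C[Si](C)(C)C#CCC[C@H]1[C@H](C)[C@H](O[Si](C)(C)C(C)(C)C)C[C@H]2[C@@](C)(C(=O)OC)C(=O)CC[C@@]21C | intermediate
18 | C3 (4-methylbenzenesulfonyl)hydrazone of 17 | C[Si](C)(C)C#CCC[C@H]1[C@H](C)[C@H](O[Si](C)(C)C(C)(C)C)C[C@H]2[C@@](C)(C(=O)OC)C(=NNS(=O)(=O)c3ccc(C)cc3)CC[C@@]21C | intermediate (not isolated)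
19 | methyl 7α-[(tert-butyldimethylsilyl)oxy]-16-(trimethylsilyl)-14,15-dinor-8βH-labd-13(16)-yn-19-oate | C[Si](C)(C)C#CCC[C@H]1[C@H](C)[C@H](O[Si](C)(C)C(C)(C)C)C[C@H]2[C@@](C)(C(=O)OC)CCC[C@@]21C | intermediate
20 | methyl 7α-hydroxy-14,15-dinor-8βH-labd-13(16)-yn-19-oate | C#CCC[C@H]1[C@H](C)[C@H](O)C[C@H]2[C@@](C)(C(=O)OC)CCC[C@@]21C | intermediate
21 | methyl 14,15-dinorlabd-7-en-13(16)-yn-19-oate | C#CCC[C@H]1C(C)=CC[C@H]2[C@@](C)(C(=O)OC)CCC[C@@]21C | intermediate
22 | methyl 7α,8α-dihydroxy-14,15-dinorlabd-13(16)-yn-19-oate | C#CCC[C@H]1[C@](C)(O)[C@H](O)C[C@H]2[C@@](C)(C(=O)OC)CCC[C@@]21C | intermediate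
23 | 14,15-dinorlabd-13(16)-yne-7α,8α,19-triol | C#CCC[C@H]1[C@](C)(O)[C@H](O)C[C@H]2[C@@](C)(CO)CCC[C@@]21C | intermediate
24 | labda-13(16),14-diene-7α,8α,19-triol | C=CC(=C)CC[C@H]1[C@](C)(O)[C@H](O)C[C@H]2[C@@](C)(CO)CCC[C@@]21C | intermediate
25 | 3-[(7α,8α-dihydroxylabda-13(16),14-dien-19-yl)oxy]-3-oxopropanoic acid | C=CC(=C)CC[C@H]1[C@](C)(O)[C@H](O)C[C@H]2[C@@](C)(COC(=O)CC(=O)O)CCC[C@@]21C | intermediate
26 | 4-hydroxybenzaldehyde | O=Cc1ccc(O)cc1 | starting material
27 | 7α,8α-dihydroxylabda-13(16),14-dien-19-yl (E)-3-(4-hydroxyphenyl)prop-2-enoate | C=CC(=C)CC[C@H]1[C@](C)(O)[C@H](O)C[C@H]2[C@@](C)(COC(=O)/C=C/c3ccc(O)cc3)CCC[C@@]21C | target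

**Total step count:** 18
**Longest linear sequence:** 18 steps (1 → 27)

**Steps most likely to fail**

Step 9. Hydrogen-atom transfer to the tertiary C10 radical (net hydrogenation of the methylidene group), or hydride reduction and oligomerisation of the vinyl ketone, may outrun the 6-endo ring closure. The fallback generates the same radical by halogen abstraction under a low, controlled hydride concentration. It sets out from 12: Markovnikov hydrochlorination (HCl, CH2Cl2, −78 °C) should give the tertiary chloride methyl 2-[(1S,3S,4S,5R)-5-[(tert-butyldimethylsilyl)oxy]-2-chloro-2,4-dimethyl-3-[4-(trimethylsilyl)but-3-yn-1-yl]cyclohexyl]acetate F1. Aldol addition to acrolein as in step 7 gives the hydroxy ester methyl 2-[(1S,3S,4S,5R)-5-[(tert-butyldimethylsilyl)oxy]-2-chloro-2,4-dimethyl-3-[4-(trimethylsilyl)but-3-yn-1-yl]cyclohexyl]-3-hydroxypent-4-enoate F2, and Dess–Martin oxidation as in step 8 gives the chloro β-keto ester methyl 2-[(1S,3S,4S,5R)-5-[(tert-butyldimethylsilyl)oxy]-2-chloro-2,4-dimethyl-3-[4-(trimethylsilyl)but-3-yn-1-yl]cyclohexyl]-3-oxopent-4-enoate F3. Bu3SnH added by syringe pump with AIBN in benzene at 80 °C abstracts chlorine, the C10 radical closes ring A, and the route is rejoined at 16.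

Step 1. The copper catalyst may discriminate poorly between the enone faces at the hindered β-carbon next to the spiroketal (low enantiomeric excess), or trapping of the magnesium enolate may be sluggish. The fallback replaces asymmetric catalysis by resolution. It sets out from 1 and 2: the addition is run with CuI (10 mol %) and no chiral ligand, followed by MeI/DMPU, and gives 5 together with its enantiomer (6R,7R)-7-methyl-6-[4-(trimethylsilyl)but-3-yn-1-yl]-1,4-dioxaspiro[4.5]decan-8-one F4. LiBH(sBu)3 reduction gives 6 together with (6R,7R,8S)-7-methyl-6-[4-(trimethylsilyl)but-3-yn-1-yl]-1,4-dioxaspiro[4.5]decan-8-ol F5. (R)-1-Phenylethyl isocyanate with DMAP converts the pair into the diastereomeric carbamates (6S,7S,8R)-7-methyl-6-[4-(trimethylsilyl)but-3-yn-1-yl]-1,4-dioxaspiro[4.5]decan-8-yl N-[(R)-1-phenylethyl]carbamate F6 and (6R,7R,8S)-7-methyl-6-[4-(trimethylsilyl)but-3-yn-1-yl]-1,4-dioxaspiro[4.5]decan-8-yl N-[(R)-1-phenylethyl]carbamate F7, which are separated by chromatography. LiAlH4 cleavage of F6 returns the route at 6.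

Step 11. The hydrazide may condense incompletely with the neopentyl-type C3 ketone, or the non-enolisable β-keto ester may undergo retro-Claisen cleavage on prolonged heating. The fallback is a radical deoxygenation (Barton–McCombie). It sets out from 17: NaBH4 in MeOH should give the equatorial alcohol methyl 7α-[(tert-butyldimethylsilyl)oxy]-3β-hydroxy-16-(trimethylsilyl)-14,15-dinor-8βH-labd-13(16)-yn-19-oate F8. NaH, CS2 and then MeI give the xanthate methyl 7α-[(tert-butyldimethylsilyl)oxy]-3β-{[(methylsulfanyl)carbonothioyl]oxy}-16-(trimethylsilyl)-14,15-dinor-8βH-labd-13(16)-yn-19-oate F9. Bu3SnH and AIBN in toluene at 110 °C remove the C3 oxygen, and the route is rejoined at 19.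

**Further compounds**

F1 | step 9 | methyl 2-[(1S,3S,4S,5R)-5-[(tert-butyldimethylsilyl)oxy]-2-chloro-2,4-dimethyl-3-[4-(trimethylsilyl)but-3-yn-1-yl]cyclohexyl]acetate (C2 epimers) | C[Si](C)(C)C#CCC[C@H]1[C@H](C)[C@H](O[Si](C)(C)C(C)(C)C)C[C@@H](CC(=O)OC)C1(C)Cl
F2 | step 9 | methyl 2-[(1S,3S,4S,5R)-5-[(tert-butyldimethylsilyl)oxy]-2-chloro-2,4-dimethyl-3-[4-(trimethylsilyl)but-3-yn-1-yl]cyclohexyl]-3-hydroxypent-4-enoate (diastereomer mixture) | C[Si](C)(C)C#CCC[C@H]1[C@H](C)[C@H](O[Si](C)(C)C(C)(C)C)C[C@@H](C(C(=O)OC)C(O)C=C)C1(C)Cl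
F3 | step 9 | methyl 2-[(1S,3S,4S,5R)-5-[(tert-butyldimethylsilyl)oxy]-2-chloro-2,4-dimethyl-3-[4-(trimethylsilyl)but-3-yn-1-yl]cyclohexyl]-3-oxopent-4-enoate (diastereomer mixture) | C[Si](C)(C)C#CCC[C@H]1[C@H](C)[C@H](O[Si](C)(C)C(C)(C)C)C[C@@H](C(C(=O)OC)C(=O)C=C)C1(C)Cl
F4 | step 1 | (6R,7R)-7-methyl-6-[4-(trimethylsilyl)but-3-yn-1-yl]-1,4-dioxaspiro[4.5]decan-8-one | C[Si](C)(C)C#CCC[C@@H]1[C@@H](C)C(=O)CCC12OCCO2
F5 | step 1 | (6R,7R,8S)-7-methyl-6-[4-(trimethylsilyl)but-3-yn-1-yl]-1,4-dioxaspiro[4.5]decan-8-ol | C[Si](C)(C)C#CCC[C@@H]1[C@@H](C)[C@@H](O)CCC12OCCO2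
F6 | step 1 | (6S,7S,8R)-7-methyl-6-[4-(trimethylsilyl)but-3-yn-1-yl]-1,4-dioxaspiro[4.5]decan-8-yl N-[(R)-1-phenylethyl]carbamate | C[Si](C)(C)C#CCC[C@H]1[C@H](C)[C@H](OC(=O)N[C@H](C)c3ccccc3)CCC12OCCO2
F7 | step 1 | (6R,7R,8S)-7-methyl-6-[4-(trimethylsilyl)but-3-yn-1-yl]-1,4-dioxaspiro[4.5]decan-8-yl N-[(R)-1-phenylethyl]carbamate | C[Si](C)(C)C#CCC[C@@H]1[C@@H](C)[C@@H](OC(=O)N[C@H](C)c3ccccc3)CCC12OCCO2
F8 | step 11 | methyl 7α-[(tert-butyldimethylsilyl)oxy]-3β-hydroxy-16-(trimethylsilyl)-14,15-dinor-8βH-labd-13(16)-yn-19-oate | C[Si](C)(C)C#CCC[C@H]1[C@H](C)[C@H](O[Si](C)(C)C(C)(C)C)C[C@H]2[C@@](C)(C(=O)OC)[C@@H](O)CC[C@@]21C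
F9 | step 11 | methyl 7α-[(tert-butyldimethylsilyl)oxy]-3β-{[(methylsulfanyl)carbonothioyl]oxy}-16-(trimethylsilyl)-14,15-dinor-8βH-labd-13(16)-yn-19-oate | C[Si](C)(C)C#CCC[C@H]1[C@H](C)[C@H](O[Si](C)(C)C(C)(C)C)C[C@H]2[C@@](C)(C(=O)OC)[C@@H](OC(=S)SC)CC[C@@]21C
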